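(The constants were set for the occasion; no experiment stands behind them.)

If solid substrate stands in excess under a held gas, the bench habit is to put both feeds of the product-forming step at their ceilings.

    solid substrate + target → side product (k1 = 0.00822 M⁻¹ s⁻¹)
    target ⇌ isomer of the product (K2 = 12.3, k2 = 3.35 × 10⁻⁴ s⁻¹)
    dissolved substrate + partner → target (k3 = 0.231 M⁻¹ s⁻¹)
    gas ⇌ partner, rate k4*(csat - [partner]) (k4 = 0.00277 s⁻¹, csat = 3.2 mM)
    solid substrate ⇌ dissolved substrate, rate k5*(cs5 - [dissolved substrate]) while solid is left; crystals form when [dissolved substrate] > cs5 (cs5 = 9.2 mM, k5 = 0.00407 s⁻¹)

| setting | west | north-east | south | east |
|---|---|---|---|---|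
| solid substrate | 0.010 M | 0.020 M | 0.040 M | 0.080 M |
| gas | 3.2 mM (held) | 3.2 mM (held) | 3.2 mM (held) | 3.2 mM (held) |
| time | 3.0 h | 3.0 h | 3.0 h | 3.0 h |

- percent here means solid substrate units held: one side product counts as two
- solid substrate is a solid; its amount is given per volume of the solution
- at the start none of partner is dissolved
- at the start none of the solid substrate is in solution
- "hardly changes" means that all values lie within two and a half points (for a concentration: within two and a half percent of the largest)
- run time (west): 3.0 h

- [target] at the end for west, north-east, south, east, in this order
- the shape of the row from first to last (falls, then rises / falls all the way / hardly changes / rises, then falls / rises all the way)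

That rule of thumb sets dissolved substrate at its solubility 9.2 mM and partner at its saturation 3.2 mM, and so target forms at 24.5 mM h⁻¹. Its border appears in a ratio of given numbers: partner is consumed with the coefficient 0.00213 s⁻¹ and replaced with 0.00277 s⁻¹, a ratio of 0.767, larger than 0.5, so partner cannot be treated as saturated.

The way on is a quasi-steady state, iterated. With dissolved substrate at its solubility, the balance of crossing against consumption puts partner at 1.81 mM, and the rate falls to 13.9 mM h⁻¹. Going round once more, dissolved substrate must lag its solubility by that rate over the dissolution coefficient, which leaves it at 8.25 mM. Partner then stands at 1.90 mM. The supply rate r, the rate at which target is made while solid stands, comes to 13.0 mM h⁻¹, about half of the bench figure.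

Over the run, r amounts to 39.0 mM of target. The west and north-east charges are smaller than that, so by this reckoning their solid does not last to the end. The east charge is larger, and if solid lasts there, the target made comes to 48.8 % of the charge. This reckoning stops at that total and does not split it among target, isomer of the product and side product.

The forecast gives 0.0013 M, 0.0028 M, 0.0082 M and 0.0073 M, a row that rises, then falls, on the ground that “the large excess of solid keeps consuming target into side product”.

The flasks end with target at 0.00128 M, 0.00304 M, 0.00819 M and 0.00724 M, so the row rises, then falls. The east flask still holds 21.8 % of its solid at the end. There, target, isomer of the product and the side product percent divided by 2 add up to 47.7 % of the charge, against 48.8 % from r. In the south flask after 1.50 h, with solid at 23.9 %, the same count gives 46.4 %, against 48.8 % from r.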